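**The choice.** Should your next charge of starting material go into the continuous tank or the closed flask? The amounts and the readings so far are these.

| flask | starting material | remark | time |
|---|---|---|---|
| Wednesday's | 0.050 M | run made earlier |  |
| Saturday's | 0.025 M | run made earlier |  |
| Friday's | 0.038 M | run made earlier |  |
| blue | 0.050 M | a single well-mixed tank run continuously and read at steady state, 2.5 min in it on average |  |
| green | 0.050 M | everything together in a closed stirred flask, run for 2.5 min | 2.5 min |

| run | time / min | target / % | side product / % | starting material / % |
|---|---|---|---|---|
| Wednesday's | 0.200 | 0 | 8 | 60 |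
| Wednesday's | 0.333 | 5 | 10 | 39 |
| Wednesday's | 0.500 | 10 | 16 | 23 |
| Wednesday's | 0.833 | 32 | 16 | 8 |
| Wednesday's | 1.50 | 60 | 20 | 2 |
| Wednesday's | 2.50 | 77 | 19 | 0 |
| Saturday's | 0.250 | 6 | 4 | 53 |
| Saturday's | 0.417 | 10 | 9 | 34 |
| Saturday's | 0.667 | 23 | 9 | 16 |
| Saturday's | 1.00 | 43 | 11 | 8 |
| Saturday's | 2.00 | 80 | 11 | 2 |
| Saturday's | 3.00 | 87 | 10 | 0 |
| Friday's | 0.500 | 11 | 15 | 26 |
| Friday's | 1.00 | 43 | 15 | 8 |
| Friday's | 1.50 | 65 | 15 | 2 |
| Friday's | 2.00 | 74 | 14 | 0 |
| Friday's | 2.50 | 79 | 14 | 0 |
| Friday's | 3.00 | 83 | 17 | 0 |

(each reading ± 1.5 percentage points)

- percent here means starting material units held: one side product counts as two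
- the stated concentrations are those of everything mixed, before any reaction; amounts are the same in each set-up
- the analysis behind the earlier runs scatters by 1.5 percentage points, standard deviation
- the earlier runs were made in a closed, stirred flask

1. the set-up with the highest share of target in all that became target or side product, at the outlet or at the end ("none" if the first two lie within 2 percentage points) (blue / green / none)
2. share of target in all that became target or side product, at the outlet or at the end, blue
3. share of target in all that became target or side product, at the outlet or at the end, green

**Side product.** Wednesday's run ended with 19% side product and Saturday's with 10%, about half, from half the charge. The target's share (the selectivity) at those last readings, at 2.50 min and 3.00 min, rose from 80.2% to 89.7%. So I watch how much starting material stands in the vessel.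

**Counting turnovers.** Wednesday's reading of 23% at 0.500 min gives a first-order decay constant of about 2.94 min⁻¹, and Friday's 26% at 0.500 min sits close to it with a smaller charge. Turnovers, this constant times the time in the vessel, come to 7.35 for 2.5 min. A well-mixed tank at steady state, with first-order loss of its feed, holds one part in one plus the turnovers, here 12.0%.

**My reckoning.** Green starts at 0.050 M and repeats Wednesday's run, so I take 80.2% for it. I reckon blue's tank at 0.00599 M, less than Saturday's charge of 0.025 M, so I take 89.7% as a rough mark for blue and choose the tank.

**The forecast.** It gave blue, with 89% for blue and 80% for green: “the tank holds starting material at only about 12% of feed, which suppresses the bimolecular path”.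

**The result.** Blue gives 89.0% and green 79.4%, 9.6 percentage points apart, so the best set-up is blue.

    intermediate C → target (k = 0.190 s⁻¹)
    intermediate A → intermediate B (k = 0.0970 s⁻¹)
    intermediate B ⇌ intermediate C (K = 2.00, k = 0.0400 s⁻¹)
    starting material → intermediate A (k = 0.0410 s⁻¹)
    starting material + intermediate A → side product (k = 0.710 M⁻¹ s⁻¹)
    intermediate C ⇌ intermediate D (K = 0.700, k = 0.0170 s⁻¹)

The step from intermediate C to intermediate D makes no difference to blue's share. Blue's tank holds 13.5% starting material, against the 12.0% counted from turnovers. Green read at 0.667 min has had 1.96 turnovers, which reckon to 14.1% left in that closed flask, and it holds 15.8%.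

The runs stem from a simulated flask for substances that don't exist.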